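**Retrosynthetic overview**

- The target is a (2S,3S,4R,5R)-2,5-diaryl-3,4-dimethyloxolane, numbered O1, C2 (bears ring A, 3-hydroxy-4,5-dimethoxyphenyl), C3, C4, C5 (bears ring B, 3,4,5-trimethoxyphenyl). One formal [3+2] disconnection of O1–C5 and C2–C3 leads to 3-acetoxy-4,5-dimethoxybenzaldehyde (carbonyl C becomes C2, carbonyl O becomes O1) and (E)-1,2,3-trimethoxy-5-(2-methylbut-2-en-1-yl)benzene (C3, C4, C5, both methyls, ring B).
- Enabling feature: C5 is a benzylic CH2 lying between the C3=C4 double bond and ring B. A cation created at C4 by C2–C3 bond formation can therefore move by 1,2-hydride shift to a para-methoxybenzylic cation at C5, which O1 captures. The cis C3/C4 methyl pair is the anti-addition image of the E alkene, and both C–O bonds of the oxolane are benzylic and ionisable, so C2 and C5 can converge on the stable configuration.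
- The alkene comes from an sp3–sp2 Suzuki coupling of 3,4,5-trimethoxybenzyl chloride with (Z)-2-buten-2-yl pinacolboronate; the ring A phenol is carried as an acetate.
- Ring order: the oxolane is the only ring formed (step 3); deacetylation (step 4) ends the route.

Key step: step 3

Assumption: the benzyl chloride, the alkenyl boronate (the syn-hydroboration product of but-2-yne with pinacolborane) and the phenol aldehyde used as starting materials are taken as catalogue chemicals.

**Step 1**
Reactants: 1 5-(chloromethyl)-1,2,3-trimethoxybenzene; 2 (Z)-2-(but-2-en-2-yl)-4,4,5,5-tetramethyl-1,3,2-dioxaborolane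
Product: 3 (E)-1,2,3-trimethoxy-5-(2-methylbut-2-en-1-yl)benzene
Conditions: Pd(OAc)2 (2 mol%), SPhos (4 mol%), K3PO4 (2 equiv), toluene/H2O 10:1, 80 °C
Reagents that add atoms: none
Why: Suzuki–Miyaura coupling of a benzylic chloride with an alkenyl boronate proceeds with retention of alkene geometry, so the Z boronate (methyls cis) should give the E alkene with the two methyl groups cis, which is the geometry step 3 needs.

**Step 2**
Reactants: 4 3-hydroxy-4,5-dimethoxybenzaldehyde
Product: 5 3-acetoxy-4,5-dimethoxybenzaldehyde
Conditions: Ac2O (1.2 equiv), pyridine, DMAP (cat.), CH2Cl2, 0 °C to rt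
Reagents that add atoms: acetic anhydride CC(=O)OC(C)=O
Why: O-acylation of the phenol masks the acidic OH and lowers the nucleophilicity of ring A before the cationic step.

**Step 3**
Reactants: 3 (E)-1,2,3-trimethoxy-5-(2-methylbut-2-en-1-yl)benzene; 5 3-acetoxy-4,5-dimethoxybenzaldehyde
Product: 8 (2S,3S,4R,5R)-2-(3-acetoxy-4,5-dimethoxyphenyl)-3,4-dimethyl-5-(3,4,5-trimethoxyphenyl)oxolane, via C4 carbocation 6 (not isolated), via C5 benzylic carbocation 7 (not isolated)
Conditions: chiral IDPi Brønsted acid (confined imidodiphosphorimidate from two 3,3′-diaryl-BINOL units with N-triflyl groups, 5 mol%), CH2Cl2, 4 Å MS, −60 to −20 °C, then 0 °C; Et3N quench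
Reagents that add atoms: none
Why: Proposed new method: the acid-bound aldehyde 5 is attacked at its carbonyl carbon by C3 of alkene 3 (Prins-type addition, C2–C3 bond) to give the tertiary C4 carbocation 6, a 1,2-hydride shift from the benzylic C5 methylene then gives the C5 carbocation 7, and the C2 hydroxyl collapses on C5 (O1–C5 bond) with return of the proton to the catalyst, an atom-economic formal [3+2] annulation. The closest known reaction types are the Lewis-acid [3+2] annulation of crotylsilanes with aldehydes (a 1,2-silyl shift takes the place of the hydride shift), IDPi-catalysed asymmetric additions of unactivated dienes and allylsilanes to aromatic aldehydes, and interrupted carbonyl–olefin metathesis under Brønsted acid. The oxolane closes by cation–hydroxyl collapse at C5, formally 5-exo-trig because the aryl-delocalised cation lies outside the new ring. C3 is set by the catalyst (the antipode is chosen that sends the aldehyde carbon to the Si face of C3), C4 by migration of hydrogen anti to the new C2–C3 bond across the E alkene (this places the two methyl groups cis), C5 by closure trans to the C4 methyl, and C2 by the catalyst-controlled aldehyde face. Both C–O bonds of the product are para-alkoxybenzylic and should re-ionise under the acid on warming, so a C2 or C5 epimer is expected to drain into the 2,5-cis isomer with each aryl trans to its neighbouring methyl, the most stable arrangement for a fixed cis-3,4-dimethyl pair. The step needs the hydride shift to outrun proton loss from 6, oxetane collapse and Friedel–Crafts attack on ring B; the non-basic confined counter-anion, the absence of a metal Lewis acid, the low temperature and the cation-stabilising ring B at C5 are relied on for this.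

**Step 4**
Reactants: 8 (2S,3S,4R,5R)-2-(3-acetoxy-4,5-dimethoxyphenyl)-3,4-dimethyl-5-(3,4,5-trimethoxyphenyl)oxolane
Product: 9 (2S,3S,4R,5R)-2-(3-hydroxy-4,5-dimethoxyphenyl)-3,4-dimethyl-5-(3,4,5-trimethoxyphenyl)oxolane
Conditions: K2CO3 (0.2 equiv), MeOH, 0 °C to rt; aq. NH4Cl
Reagents that add atoms: none
Why: base-catalysed transesterification of the aryl acetate to methanol frees the phenol without touching any stereocentre or the benzylic ether bonds.

**Compound list**

1 | 5-(chloromethyl)-1,2,3-trimethoxybenzene (3,4,5-trimethoxybenzyl chloride) | COc1cc(CCl)cc(OC)c1OC | starting material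
2 | (Z)-2-(but-2-en-2-yl)-4,4,5,5-tetramethyl-1,3,2-dioxaborolane | C/C=C(\C)B1OC(C)(C)C(C)(C)O1 | starting material
3 | (E)-1,2,3-trimethoxy-5-(2-methylbut-2-en-1-yl)benzene | C/C=C(\C)Cc1cc(OC)c(OC)c(OC)c1 | intermediate
4 | 3-hydroxy-4,5-dimethoxybenzaldehyde | COc1cc(C=O)cc(O)c1OC | starting material
5 | 3-acetoxy-4,5-dimethoxybenzaldehyde (5-formyl-2,3-dimethoxyphenyl acetate) | COc1cc(C=O)cc(OC(C)=O)c1OC | intermediate
6 | C4 carbocation: open-chain tertiary cation after C2–C3 bond formation, C2 and C3 configured as in 8, IDPi anion as counter-ion | COc1cc([C@@H](O)[C@@H](C)[C+](C)Cc2cc(OC)c(OC)c(OC)c2)cc(OC(C)=O)c1OC | intermediate (not isolated)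
7 | C5 benzylic carbocation: open-chain cation after the 1,2-hydride shift, C2, C3 and C4 configured as in 8, IDPi anion as counter-ion | COc1cc([C@@H](O)[C@@H](C)[C@@H](C)[CH+]c2cc(OC)c(OC)c(OC)c2)cc(OC(C)=O)c1OC | intermediate (not isolated)
8 | (2S,3S,4R,5R)-2-(3-acetoxy-4,5-dimethoxyphenyl)-3,4-dimethyl-5-(3,4,5-trimethoxyphenyl)oxolane | COc1cc([C@H]2O[C@@H](c3cc(OC)c(OC)c(OC)c3)[C@H](C)[C@@H]2C)cc(OC(C)=O)c1OC | intermediate
9 | (2S,3S,4R,5R)-2-(3-hydroxy-4,5-dimethoxyphenyl)-3,4-dimethyl-5-(3,4,5-trimethoxyphenyl)oxolane | COc1cc([C@H]2O[C@@H](c3cc(OC)c(OC)c(OC)c3)[C@H](C)[C@@H]2C)cc(O)c1OC | target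

Total step count: 4. Longest linear sequence: 3 steps (1 to 3 to 8 to 9, or 4 to 5 to 8 to 9).

**Steps most likely to fail**

1. Step 3 (key step). What may go wrong: the cationic cascade can leave the intended path. Carbocation 6 may lose a proton (ene-type outcome), rotate about the C3–C4 bond or undergo aryl participation before the anti hydride shift (loss of the cis-dimethyl relation). The activated aldehyde may attack ring B in a Friedel–Crafts sense, or facial selectivity at C3 may be poor (low enantiomeric purity).

2. Step 1. What may go wrong: slow transmetalation of the α-branched alkenyl boronate lets protodeboronation compete, and palladium hydride species may move the double bond into conjugation with ring B or erode the E geometry on which the cis-dimethyl relation depends.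
Fallback, setting out from benzyl chloride 1 and coming back at alkene 3, with the polarity of the coupling reversed. Chloride 1 is converted with zinc dust and LiCl in THF into (3,4,5-trimethoxybenzyl)zinc chloride F1. A Negishi coupling of F1 with commercial (E)-2-bromobut-2-ene (Pd(OAc)2, SPhos, THF, rt) should give 3 with retention of the alkene geometry.

3. Step 4. What may go wrong: failure of the protecting group, either by early loss or migration of the acetyl group under the strong acid of step 3, or by air oxidation of the electron-rich phenolate in basic methanol.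
Fallback, setting out from phenol aldehyde 4 and coming back at target 9, with an acid-stable ether removed under neutral reductive conditions. Aldehyde 4 is benzylated (BnBr, K2CO3, DMF) to 3-(benzyloxy)-4,5-dimethoxybenzaldehyde F2. The annulation with alkene 3 under the conditions of step 3 should give (2S,3S,4R,5R)-2-[3-(benzyloxy)-4,5-dimethoxyphenyl]-3,4-dimethyl-5-(3,4,5-trimethoxyphenyl)oxolane F3. Hydrogenolysis (H2, 1 atm, Pd/C, EtOAc) then gives 9.

**Further compounds**

F1 | step 1 | (3,4,5-trimethoxybenzyl)zinc chloride | COc1cc(C[Zn]Cl)cc(OC)c1OC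
F2 | step 4 | 3-(benzyloxy)-4,5-dimethoxybenzaldehyde | COc1cc(C=O)cc(OCc2ccccc2)c1OC
F3 | step 4 | (2S,3S,4R,5R)-2-[3-(benzyloxy)-4,5-dimethoxyphenyl]-3,4-dimethyl-5-(3,4,5-trimethoxyphenyl)oxolane | COc1cc([C@H]2O[C@@H](c3cc(OC)c(OC)c(OC)c3)[C@H](C)[C@@H]2C)cc(OCc4ccccc4)c1OC
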